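**Plan**
1. Retrosynthesis: the four O-methyl groups are removed first, then C2 is returned to the cis configuration and the C4 phenol to its 4-methoxybenzyl ether. The C2–C3 bond of the dihydrofuran ring is cut next, giving a diaryl carbene centred on C3.
2. Further cuts: the ring A–benzofuran biaryl bond (Suzuki), the two aryl–O bonds of ring A (double SNAr on a 2,6-difluorobenzophenone) and the ring A–carbonyl bond (aryllithium plus aldehyde).
3. Forward order: ring A is joined to the 3,5-dimethoxyphenyl carbon, both fluorides become 4-methoxybenzyloxy arms, the 6-methoxybenzofuran is attached, the ketone becomes a hydrazone, and the dihydrofuran ring is closed last by C2–C3 bond formation.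
4. Enabling feature: C3 sits on ring A between the two oxygen-bearing carbons C4 and C7a, so a carbene at C3 is 1,5 to a hydridic OCH2 hydrogen, activated by O1 and the 4-methoxyphenyl ring. Ring A is locally twofold-symmetric, so the two arms are identical: one becomes C2/O1, the other protects the C4 phenol.
5. Stereochemistry: the chiral dirhodium carboxylate sets C3 as S and delivers the cis (2R,3S) ring. Reversible acid ionisation of the C2–O1 bond to a 4-methoxybenzylic cation then inverts C2 to the thermodynamic trans (2S,3S) isomer; C3 is not touched.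

Key step: step 6

Assumption: Rh2(S-PTAD)4 is taken as the catalyst antipode that gives the (3S) centre; if a first run shows the opposite sense, Rh2(R-PTAD)4, equally available, is used with no other change.

**Step 1**
Reactants: 1 1-bromo-3,5-difluorobenzene; 2 3,5-dimethoxybenzaldehyde
Product: 4 racemic (4-bromo-2,6-difluorophenyl)(3,5-dimethoxyphenyl)methanol, via aryllithium 3 (not isolated)
Conditions: LiN(iPr)2 (1.05 equiv), THF, −78 °C; then 2, −78 °C; aq. NH4Cl
Reagents that add atoms: none
Why: Directed ortho-lithiation at the most acidic C–H, flanked by both fluorines, gives aryllithium 3 (kept below −70 °C), which adds 1,2 to the aldehyde; the carbinol centre is racemic and is erased in step 2.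

**Step 2**
Reactants: 4 racemic (4-bromo-2,6-difluorophenyl)(3,5-dimethoxyphenyl)methanol
Product: 5 (4-bromo-2,6-difluorophenyl)(3,5-dimethoxyphenyl)methanone
Conditions: Dess–Martin periodinane, CH2Cl2, rt
Reagents that add atoms: none
Why: Dess–Martin oxidation of a secondary diaryl carbinol; no other oxidisable group is present.

**Step 3**
Reactants: 5 (4-bromo-2,6-difluorophenyl)(3,5-dimethoxyphenyl)methanone; 6 (4-methoxyphenyl)methanol
Product: 8 {4-bromo-2,6-bis[(4-methoxybenzyl)oxy]phenyl}(3,5-dimethoxyphenyl)methanone, via the monofluoro mono-ether ketone 7 (not isolated)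
Conditions: 6 (2.3 equiv), NaH (2.4 equiv), THF/DMF, 0 °C → 40 °C
Reagents that add atoms: none
Why: Twofold nucleophilic aromatic substitution (addition–elimination) of the fluorides ortho to the aroyl group by sodium 4-methoxybenzyl oxide; fluoride leaves far faster than the para bromide, which is kept for step 4.

**Step 4**
Reactants: 8 {4-bromo-2,6-bis[(4-methoxybenzyl)oxy]phenyl}(3,5-dimethoxyphenyl)methanone; 9 (6-methoxy-1-benzofuran-2-yl)boronic acid
Product: 10 {2,6-bis[(4-methoxybenzyl)oxy]-4-(6-methoxy-1-benzofuran-2-yl)phenyl}(3,5-dimethoxyphenyl)methanone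
Conditions: Pd(OAc)2 (3 mol %), SPhos (6 mol %), K3PO4, 9 (1.5 equiv), THF/H2O, 50 °C
Reagents that add atoms: none
Why: Suzuki–Miyaura coupling of an unhindered aryl bromide; the fast palladium diacetate/SPhos system at moderate temperature should outrun protodeboronation of the 2-benzofuranylboronic acid, and the ketone and ethers are inert.

**Step 5**
Reactants: 10 {2,6-bis[(4-methoxybenzyl)oxy]-4-(6-methoxy-1-benzofuran-2-yl)phenyl}(3,5-dimethoxyphenyl)methanone
Product: 11 hydrazone of ketone 10 (E/Z mixture)
Conditions: N2H4·H2O (20 equiv), AcOH (cat.), n-BuOH, 110 °C, sealed tube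
Reagents that add atoms: hydrazine hydrate (NN.O)
Why: Acid-catalysed condensation of the hindered diaryl ketone with a large excess of the small alpha-effect nucleophile hydrazine (the excess suppresses azine formation); the C=N geometry is lost in step 6, so the E/Z mixture does not matter.

**Step 6**
Reactants: 11 hydrazone of ketone 10
Product: 13 (2R,3S)-3-(3,5-dimethoxyphenyl)-4-[(4-methoxybenzyl)oxy]-6-(6-methoxy-1-benzofuran-2-yl)-2-(4-methoxyphenyl)-2,3-dihydro-1-benzofuran (cis), via diaryldiazomethane 12 (not isolated)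
Conditions: MnO2 (8 equiv), CH2Cl2, 0 °C; filtration through Celite; filtrate added slowly to Rh2(S-PTAD)4 (1 mol %; PTAD = (1-adamantyl)(N-phthalimido)acetate), CH2Cl2, −20 °C → rt
Reagents that add atoms: none
Why: MnO2 dehydrogenates the hydrazone to diaryldiazomethane 12, which loses N2 on the dirhodium tetracarboxylate to give an electrophilic donor/donor rhodium carbene at the future C3. The carbene carbon lies 1,5 to the OCH2 hydrogens of either ortho 4-methoxybenzyloxy arm, and these C–H bonds are hydridic because O1 and the 4-methoxyphenyl ring stabilise positive charge at C2, so insertion should proceed by an asynchronous hydride shift to C3 with immediate C2–C3 collapse; the closest known reaction type is the enantioselective rhodium-catalysed intramolecular C–H insertion of diaryl (donor/donor) carbenes into benzyl ethers, which gives cis-2,3-diaryl-2,3-dihydrobenzofurans. The dihydrofuran ring closes in the 1,5-insertion mode through a five-membered cyclic transition state. C3 is set by the carbene face that the chiral PTAD carboxylate wall leaves open, and C2 by which enantiotopic methylene hydrogen is transferred, the compact transition state placing the two aryl groups cis under kinetic control. The step needs site selectivity for the benzylic ether C–H, which the substrate secures through two constitutionally identical arms on ring A (either gives 13), no other C–H within 1,5 reach and a benzofuran C2=C3 bond out of intramolecular reach; slow addition at low concentration suppresses azine formation.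

**Step 7**
Reactants: 13 (2R,3S)-3-(3,5-dimethoxyphenyl)-4-[(4-methoxybenzyl)oxy]-6-(6-methoxy-1-benzofuran-2-yl)-2-(4-methoxyphenyl)-2,3-dihydro-1-benzofuran
Product: 14 (2S,3S)-3-(3,5-dimethoxyphenyl)-6-(6-methoxy-1-benzofuran-2-yl)-2-(4-methoxyphenyl)-2,3-dihydro-1-benzofuran-4-ol (trans)
Conditions: CF3CO2H (10 vol %), pentamethylbenzene (5 equiv), CH2Cl2, 0 °C → rt
Reagents that add atoms: none
Why: The acid cleaves the spare 4-methoxybenzyl aryl ether by SN1 ionisation (cation trapped by pentamethylbenzene in a Friedel–Crafts alkylation) and reversibly ionises the C2–O1 bond to a 4-methoxybenzylic cation, whose reclosure by either of the two equivalent ring A phenol oxygens should give the thermodynamically favoured trans isomer, inverting C2 while C3 is untouched.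

**Step 8**
Reactants: 14 (2S,3S)-3-(3,5-dimethoxyphenyl)-6-(6-methoxy-1-benzofuran-2-yl)-2-(4-methoxyphenyl)-2,3-dihydro-1-benzofuran-4-ol
Product: 15 (2S,3S)-3-(3,5-dihydroxyphenyl)-6-(6-hydroxy-1-benzofuran-2-yl)-2-(4-hydroxyphenyl)-2,3-dihydro-1-benzofuran-4-ol (CNP0112262.1)
Conditions: BBr3 (12 equiv), CH2Cl2, −78 °C → rt; then H2O, 0 °C
Reagents that add atoms: none
Why: BBr3 cleavage of the four aryl methyl ethers (Lewis acid complexation, then SN2 attack of bromide on methyl); the trans ring is already the thermodynamic isomer, so any reversible C2–O1 ionisation should return the same configuration.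

**Compound list**
1 | 1-bromo-3,5-difluorobenzene | Fc1cc(F)cc(Br)c1 | starting material
2 | 3,5-dimethoxybenzaldehyde | COc1cc(C=O)cc(OC)c1 | starting material
3 | (4-bromo-2,6-difluorophenyl)lithium | [Li]c1c(F)cc(Br)cc1F | intermediate (not isolated)
4 | racemic (4-bromo-2,6-difluorophenyl)(3,5-dimethoxyphenyl)methanol | COc1cc(cc(OC)c1)C(O)c1c(F)cc(Br)cc1F | intermediate
5 | (4-bromo-2,6-difluorophenyl)(3,5-dimethoxyphenyl)methanone | COc1cc(cc(OC)c1)C(=O)c1c(F)cc(Br)cc1F | intermediate
6 | (4-methoxyphenyl)methanol | COc1ccc(CO)cc1 | starting material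
7 | {4-bromo-2-fluoro-6-[(4-methoxybenzyl)oxy]phenyl}(3,5-dimethoxyphenyl)methanone | COc1ccc(COc2cc(Br)cc(F)c2C(=O)c2cc(OC)cc(OC)c2)cc1 | intermediate (not isolated)
8 | {4-bromo-2,6-bis[(4-methoxybenzyl)oxy]phenyl}(3,5-dimethoxyphenyl)methanone | COc1ccc(COc2cc(Br)cc(OCc3ccc(OC)cc3)c2C(=O)c2cc(OC)cc(OC)c2)cc1 | intermediate
9 | (6-methoxy-1-benzofuran-2-yl)boronic acid | COc1ccc2cc(B(O)O)oc2c1 | starting material
10 | {2,6-bis[(4-methoxybenzyl)oxy]-4-(6-methoxy-1-benzofuran-2-yl)phenyl}(3,5-dimethoxyphenyl)methanone | COc1ccc(COc2cc(-c3cc4ccc(OC)cc4o3)cc(OCc3ccc(OC)cc3)c2C(=O)c2cc(OC)cc(OC)c2)cc1 | intermediate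
11 | hydrazone of ketone 10 (E/Z mixture) | COc1ccc(COc2cc(-c3cc4ccc(OC)cc4o3)cc(OCc3ccc(OC)cc3)c2C(=NN)c2cc(OC)cc(OC)c2)cc1 | intermediate
12 | 2-[diazo(3,5-dimethoxyphenyl)methyl]-1,3-bis[(4-methoxybenzyl)oxy]-5-(6-methoxy-1-benzofuran-2-yl)benzene | COc1ccc(COc2cc(-c3cc4ccc(OC)cc4o3)cc(OCc3ccc(OC)cc3)c2C(=[N+]=[N-])c2cc(OC)cc(OC)c2)cc1 | intermediate (not isolated)
13 | (2R,3S)-3-(3,5-dimethoxyphenyl)-4-[(4-methoxybenzyl)oxy]-6-(6-methoxy-1-benzofuran-2-yl)-2-(4-methoxyphenyl)-2,3-dihydro-1-benzofuran | COc1ccc([C@@H]2Oc3cc(-c4cc5ccc(OC)cc5o4)cc(OCc4ccc(OC)cc4)c3[C@@H]2c2cc(OC)cc(OC)c2)cc1 | intermediate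
14 | (2S,3S)-3-(3,5-dimethoxyphenyl)-6-(6-methoxy-1-benzofuran-2-yl)-2-(4-methoxyphenyl)-2,3-dihydro-1-benzofuran-4-ol | COc1ccc([C@H]2Oc3cc(-c4cc5ccc(OC)cc5o4)cc(O)c3[C@@H]2c2cc(OC)cc(OC)c2)cc1 | intermediate
15 | (2S,3S)-3-(3,5-dihydroxyphenyl)-6-(6-hydroxy-1-benzofuran-2-yl)-2-(4-hydroxyphenyl)-2,3-dihydro-1-benzofuran-4-ol | Oc1ccc([C@H]2Oc3cc(-c4cc5ccc(O)cc5o4)cc(O)c3[C@@H]2c2cc(O)cc(O)c2)cc1 | target

**Totals**
Total step count: 8. Longest linear sequence: 8 steps (from 1).

**Steps most likely to fail**

Step 5. The condensation may stall because both faces of the carbonyl are shielded by the ortho benzyloxy arms, and forcing it may divert material into azine formation. Fallback, setting out from 10 and returning at 11: thionation with Lawesson's reagent (toluene, 100 °C) should give the diaryl thioketone F1. Its longer, more polarisable C=S bond should be attacked by hydrazine hydrate at room temperature (THF/EtOH), returning hydrazone 11 with loss of hydrogen sulfide.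

Step 6. The electron-rich diazo compound may be consumed by over-oxidation or azine formation before carbene transfer, or facial control may be lost at a carbene flanked by two ortho ethers. Fallback, setting out from 8 and returning at 14: 8 is used before the Suzuki coupling so that the benzophenone triplet is not quenched by the arylbenzofuran. Irradiation at 365 nm in benzene should form the same C2–C3 bond by Norrish–Yang 1,6-hydrogen abstraction and 1,5-biradical coupling, giving the racemic 3-hydroxy-dihydrobenzofuran F2. Ionic deoxygenation (Et3SiH, BF3·OEt2, CH2Cl2, −78 °C) should give the racemic bromo dihydrobenzofuran F3. Suzuki coupling with 9 under the conditions of step 4 should give the racemic dihydrobenzofuran F4, and the conditions of step 7 the racemic trans phenol F5. Preparative chiral SFC of F5 then delivers 14.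

Step 7. The released 4-methoxybenzyl cation may alkylate the electron-rich rings or the benzofuran C3 position instead of the scavenger, or the C2 equilibration may remain incomplete. Fallback, setting out from 13 and returning at 15: hydrogenolysis (H2, Pd/C, EtOAc, rt) should remove the spare benzyl ether as 4-methylanisole without generating a cation, giving the cis phenol F6. BBr3 under the conditions of step 8 should then demethylate and epimerise C2 in one operation, arriving at 15.

**Further compounds**
F1 | step 5 | {2,6-bis[(4-methoxybenzyl)oxy]-4-(6-methoxy-1-benzofuran-2-yl)phenyl}(3,5-dimethoxyphenyl)methanethione | COc1ccc(COc2cc(-c3cc4ccc(OC)cc4o3)cc(OCc3ccc(OC)cc3)c2C(=S)c2cc(OC)cc(OC)c2)cc1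
F2 | step 6 | racemic 6-bromo-3-(3,5-dimethoxyphenyl)-4-[(4-methoxybenzyl)oxy]-2-(4-methoxyphenyl)-2,3-dihydro-1-benzofuran-3-ol (diastereomer mixture) | COc1ccc(COc2cc(Br)cc3c2C(O)(c2cc(OC)cc(OC)c2)C(c2ccc(OC)cc2)O3)cc1
F3 | step 6 | racemic 6-bromo-3-(3,5-dimethoxyphenyl)-4-[(4-methoxybenzyl)oxy]-2-(4-methoxyphenyl)-2,3-dihydro-1-benzofuran (cis/trans mixture) | COc1ccc(COc2cc(Br)cc3c2C(c2cc(OC)cc(OC)c2)C(c2ccc(OC)cc2)O3)cc1
F4 | step 6 | racemic 3-(3,5-dimethoxyphenyl)-4-[(4-methoxybenzyl)oxy]-6-(6-methoxy-1-benzofuran-2-yl)-2-(4-methoxyphenyl)-2,3-dihydro-1-benzofuran (cis/trans mixture) | COc1ccc(COc2cc(-c3cc4ccc(OC)cc4o3)cc3c2C(c2cc(OC)cc(OC)c2)C(c2ccc(OC)cc2)O3)cc1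
F5 | step 6 | racemic trans-3-(3,5-dimethoxyphenyl)-6-(6-methoxy-1-benzofuran-2-yl)-2-(4-methoxyphenyl)-2,3-dihydro-1-benzofuran-4-ol | COc1ccc(C2Oc3cc(-c4cc5ccc(OC)cc5o4)cc(O)c3C2c2cc(OC)cc(OC)c2)cc1
F6 | step 7 | (2R,3S)-3-(3,5-dimethoxyphenyl)-6-(6-methoxy-1-benzofuran-2-yl)-2-(4-methoxyphenyl)-2,3-dihydro-1-benzofuran-4-ol (cis) | COc1ccc([C@@H]2Oc3cc(-c4cc5ccc(OC)cc5o4)cc(O)c3[C@@H]2c2cc(OC)cc(OC)c2)cc1
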